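**Assumptions (one line each)**
- (S)-Naringenin is treated as commercially available and cheap. Its C2 configuration is the target's (2S); I confirmed this by CIP analysis of both SMILES.
- The chelated 5-OH stays unreactive throughout. The 7-OH is the most acidic phenol and is silylated selectively under imidazole catalysis.
- The flavanone C2 centre survives because every step is neutral, mildly acidic, or buffered, so retro-oxa-Michael ring opening is avoided.

**Retrosynthesis**
1. Target ⇐ fluoride removal of the 7-O-TIPS group from 11.
2. 11 ⇐ photosensitised singlet-oxygen ene reaction at one benzylic prenyl of the 3',5'-diprenyl flavanone 9, then hydroperoxide reduction. This is the key photochemical step; it forms the C–O bond and the conjugated E-alkene.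
3. 9 ⇐ double Stille prenylation of the 3',5'-diiodo-4'-methoxy flavanone 7 ⇐ O-methylation of 5 ⇐ ortho-diiodination of 3.
4. Rings A and C come pre-formed in (S)-naringenin (1), which supplies the only stereocentre. The B-ring substituents are installed on it.

**Route**

**Step 1**
- Reactants: 1 (S)-naringenin; 2 TIPSCl
- Product: 3, (2S)-7-O-triisopropylsilyl-naringenin
- Conditions: TIPSCl (1.05 equiv), imidazole, DMF, 0 °C → rt
- Reagents that add atoms: TIPSCl, CC(C)[Si](Cl)(C(C)C)C(C)C
- Why: The 7-OH is the most acidic phenol and is silylated selectively (silyl-ether formation). The bulky silyl group later shields C6 and C8 of the A ring, and no stereocentre is touched.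

**Step 2**
- Reactants: 3; 4 N-iodosuccinimide
- Product: 5, (2S)-3',5'-diiodo-7-O-TIPS-naringenin
- Conditions: NIS (2.2 equiv), MeCN/CH2Cl2, 0 °C → rt
- Reagents that add atoms: NIS, O=C1CCC(=O)N1I
- Why: Electrophilic aromatic iodination goes ortho to the free 4'-phenol. The A ring is hindered by the 7-OTIPS and deactivated by the chelated 5-OH and the carbonyl. The conditions are neutral, so C2 is untouched.

**Step 3**
- Reactants: 5; 6 TMSCHN2
- Product: 7, (2S)-3',5'-diiodo-4'-O-methyl-7-O-TIPS-naringenin
- Conditions: TMSCHN2 (2 equiv), iPr2NEt, MeCN/MeOH (9:1), 0 °C → rt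
- Reagents that add atoms: TMSCHN2, C[Si](C)(C)C=[N+]=[N-]
- Why: Aoyama–Shioiri methylation of the acidic 2,6-diiodophenol (pKa about 7) under essentially neutral conditions. The chelated 5-OH is not methylated and C2 is not epimerised.

**Step 4**
- Reactants: 7; 8 tributyl(3-methylbut-2-enyl)stannane
- Product: 9, (2S)-3',5'-bis(3-methylbut-2-enyl)-4'-O-methyl-7-O-TIPS-naringenin
- Conditions: 8 (2.6 equiv), Pd2(dba)3 (2.5 mol%), P(2-furyl)3 (10 mol%), toluene, 90 °C
- Reagents that add atoms: prenyl-SnBu3, CC(C)=CC[Sn](CCCC)(CCCC)CCCC
- Why: Stille coupling of both aryl iodides, which are equivalent by symmetry. The conditions are base-free, so the ketone and the flavanone ring are retained. Coupling at the unhindered CH2 terminus gives the linear prenyl group.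

**Step 5**
- Reactants: 9; 10 O2
- Product: 11, (2S)-3'-[(E)-3-hydroxy-3-methylbut-1-enyl]-5'-(3-methylbut-2-enyl)-4'-O-methyl-7-O-TIPS-naringenin
- Conditions: TPP (1 mol%), O2 (1 atm), CH2Cl2, 0 °C, white LEDs, stopped at about 50% conversion with recovered 9 recycled; then PPh3 (2 equiv), 0 °C → rt
- Reagents that add atoms: O2, O=O (the tertiary OH oxygen comes from O2; PPh3 only removes the second oxygen)
- Why: Proposed new method: a Schenck singlet-oxygen ene reaction adapted to a prenyl arene, with selective abstraction of the benzylic allylic H and delivery of oxygen to the tertiary carbon. The mechanism runs through a perepoxide. The benzylic C–H is the weakest allylic C–H, and abstracting it forms a C=C conjugated with the electron-rich aryl ring. This gives the unisolated tertiary allylic hydroperoxide, Ar–CH=CH–CMe2–OOH, with the aryl group anti to the bulky CMe2OOH so the alkene is E. PPh3 then reduces it to the alcohol. The closest known chemistry is the ene reaction of 1O2 with trisubstituted alkenes, which usually gives mixtures. Here the two prenyls are equivalent (one constitutional product) and the remaining prenyl is more reactive toward 1O2 than the new, deactivated styrenyl alkene. Mono-oxidation therefore occurs statistically, and C2 is unaffected at 0 °C.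

**Step 6**
- Reactants: 11
- Product: 12, the target, (2S)-5,7-dihydroxy-4'-methoxy-3'-[(E)-3-hydroxy-3-methylbut-1-enyl]-5'-(3-methylbut-2-enyl)flavanone
- Conditions: TBAF (1.5 equiv), AcOH (3 equiv), THF, 0 °C → rt
- Reagents that add atoms: none
- Why: Fluoride cleavage of the aryl TIPS ether. The AcOH buffer prevents base-mediated flavanone ring opening, and the acid-sensitive tertiary styryl alcohol is not exposed to acid.

**Compound list**

| # | Name | SMILES | Role |
|---|---|---|---|
| 1 | (S)-naringenin | Oc1ccc([C@@H]2CC(=O)c3c(O)cc(O)cc3O2)cc1 | starting material |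
| 2 | triisopropylsilyl chloride | CC(C)[Si](Cl)(C(C)C)C(C)C | starting material (reagent) |
| 3 | (2S)-7-O-TIPS-naringenin | Oc1ccc([C@@H]2CC(=O)c3c(O)cc(O[Si](C(C)C)(C(C)C)C(C)C)cc3O2)cc1 | intermediate |
| 4 | N-iodosuccinimide | O=C1CCC(=O)N1I | starting material (reagent) |
| 5 | (2S)-3',5'-diiodo-7-O-TIPS-naringenin | Oc1c(I)cc([C@@H]2CC(=O)c3c(O)cc(O[Si](C(C)C)(C(C)C)C(C)C)cc3O2)cc1I | intermediate |
| 6 | trimethylsilyldiazomethane | C[Si](C)(C)C=[N+]=[N-] | starting material (reagent) |
| 7 | (2S)-3',5'-diiodo-4'-O-methyl-7-O-TIPS-naringenin | COc1c(I)cc([C@@H]2CC(=O)c3c(O)cc(O[Si](C(C)C)(C(C)C)C(C)C)cc3O2)cc1I | intermediate |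
| 8 | tributyl(3-methylbut-2-enyl)stannane | CC(C)=CC[Sn](CCCC)(CCCC)CCCC | starting material (reagent) |
| 9 | (2S)-3',5'-diprenyl-4'-O-methyl-7-O-TIPS-naringenin | COc1c(CC=C(C)C)cc([C@@H]2CC(=O)c3c(O)cc(O[Si](C(C)C)(C(C)C)C(C)C)cc3O2)cc1CC=C(C)C | intermediate |
| 10 | dioxygen | O=O | starting material (reagent) |
| 11 | 7-O-TIPS target | COc1c(/C=C/C(C)(C)O)cc([C@@H]2CC(=O)c3c(O)cc(O[Si](C(C)C)(C(C)C)C(C)C)cc3O2)cc1CC=C(C)C | intermediate |
| 12 | target | COc1c(/C=C/C(C)(C)O)cc([C@@H]2CC(=O)c3c(O)cc(O)cc3O2)cc1CC=C(C)C | target |

**Total steps:** 6. **Longest linear sequence:** 6 (from 1 to 12).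

**Three steps most likely to fail**
1. **Step 5 (proposed new step).** Regioselectivity may be poor: the secondary hydroperoxide from abstraction of the cis-methyl H can compete, and bis-oxidation is possible.
   - Fallback (known chemistry): mono-Stille of 7 (1 equiv stannane) to give the 5'-iodo-3'-prenyl compound, then Heck coupling with 2-methylbut-3-en-2-ol (Pd(OAc)2, phosphine, base) to give the E-styryl tertiary alcohol.
2. **Step 4.** The double coupling at hindered ortho-OMe iodides may give incomplete conversion or branched (reverse-prenyl) isomers.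
   - Fallback: Suzuki coupling of 7 with allyl-Bpin to give the 3',5'-diallyl compound, then cross-metathesis with 2-methyl-2-butene (Grubbs II) to form both prenyl groups.
3. **Step 2.** Iodination could leak onto A-ring C6/C8, and step 1 may be less than fully 7-selective.
   - Fallback: also block the A ring by converting 3 to the 5,7-bis-TIPS ether (TIPSOTf, 2,6-lutidine), or use a 7-O-allyl group in place of TIPS. The allyl group comes from 1 equiv allyl bromide/K2CO3 and is removed in the last step with Pd(PPh3)4/morpholine.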